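**Plan**

- Retrosynthesis, first cut: the C8–prenyl bond and the free 5-OH are traced back, through a retro-Cope/retro-Claisen relay, to the 5-O-prenyl ether of (S)-5,7-bis(prenyloxy)flavanone. Second cut: C4–C4a, giving an open-chain (S)-3-aryloxy-3-phenylpropanamide. Third cut: O1–C2, giving 3,5-bis(prenyloxy)phenol and an (R)-β-hydroxy amide.
- Enabling feature: ring A is a phloroglucinol. C4a is ortho to O1 and O5 and para to O7, and in the 3,5-bis(prenyloxy)phenyl ether the two carbons ortho to O1 are equivalent, so closing ring C at C4a needs no regiocontrol.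
- Forward: ring A is bought (5-bromoresorcinol), O-prenylated twice, Br is turned into OH, and the chain is joined by Mitsunobu etherification. Ring C is then closed by amide-activation acylation at C4a, which also differentiates the two prenyl ethers (one ends up peri to C4=O).
- A europium-chelated domino Claisen–Cope rearrangement then moves only the peri 5-O-prenyl group to C8 and frees 5-OH; the 7-O-prenyl ether stays.
- Stereochemistry: C2 (S) comes from commercial ethyl (R)-3-hydroxy-3-phenylpropanoate by Mitsunobu inversion; no later step makes or breaks a bond at C2.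

Key step: step 5

Assumption: the stereodescriptor of the target SMILES is read as (2S), and the Mitsunobu etherification is taken to proceed with inversion.

**Route**

Step 1
Reactants: 1 5-bromoresorcinol (5-bromobenzene-1,3-diol); 2 prenyl bromide (1-bromo-3-methylbut-2-ene)
Product: 3 1-bromo-3,5-bis(prenyloxy)benzene (prenyl = 3-methylbut-2-en-1-yl)
Conditions: prenyl bromide (2 equiv in all, slight excess), K2CO3, acetone, reflux
Reagents that add atoms: prenyl bromide (second equivalent of 2), CC(C)=CCBr
Why: twofold Williamson etherification, one molecule of prenyl bromide per phenol; the bromine lowers the ring nucleophilicity, so O-alkylation should dominate over C-prenylation.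

Step 2
Reactants: 3 1-bromo-3,5-bis(prenyloxy)benzene
Product: 6 3,5-bis(prenyloxy)phenol, via aryllithium 4 (not isolated), via lithium aryltrimethoxyborate 5 (not isolated)
Conditions: n-BuLi, THF, −78 °C; B(OMe)3, −78 °C → rt; 30% H2O2, aq. NaOH, 0 °C
Reagents that add atoms: hydrogen peroxide, OO
Why: bromine–lithium exchange should outrun ortho-lithiation at −78 °C, and borylation followed by oxidative aryl migration from boron to oxygen (organoborane oxidation) gives the phenol without the C-alkylation problems of phloroglucinol itself; basic peroxide does not epoxidise the prenyl alkenes.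

Step 3
Reactants: 7 ethyl (R)-3-hydroxy-3-phenylpropanoate; 8 dimethylamine
Product: 9 (R)-3-hydroxy-N,N-dimethyl-3-phenylpropanamide
Conditions: 40% aq. Me2NH (excess), MeOH, rt → 45 °C, sealed
Reagents that add atoms: none
Why: aminolysis of a β-hydroxy ester, assisted by the neighbouring hydroxyl, which leaves the carbinol stereocenter untouched.

Step 4
Reactants: 6 3,5-bis(prenyloxy)phenol; 9 (R)-3-hydroxy-N,N-dimethyl-3-phenylpropanamide
Product: 10 (S)-3-[3,5-bis(prenyloxy)phenoxy]-N,N-dimethyl-3-phenylpropanamide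
Conditions: PPh3, DIAD, THF, 0 °C → rt
Reagents that add atoms: none
Why: Mitsunobu reaction, in which the phenoxide displaces the benzylic oxyphosphonium group by SN2 with inversion (R → S) and so sets C2; the amide is used instead of the ester because its less acidic α-protons disfavour elimination to the cinnamoyl compound.

Step 5
Reactants: 10 (S)-3-[3,5-bis(prenyloxy)phenoxy]-N,N-dimethyl-3-phenylpropanamide
Product: 13 (S)-5,7-bis(prenyloxy)-2-phenylchroman-4-one, via O-triflyl iminium triflate 11 (not isolated), via cyclic 4-iminium triflate 12 (not isolated)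
Conditions: Tf2O, 2,6-di-tert-butyl-4-methylpyridine, CH2Cl2, −78 → 0 °C; then NaOAc/AcOH buffer (pH 5), THF–H2O, rt
Reagents that add atoms: water, O
Why: Tf2O turns the tertiary amide into an O-triflyl iminium ion (in equilibrium with the keteniminium ion after loss of an α-proton to the hindered pyridine); the ring-A carbon ortho to the ether oxygen, which is also ortho or para to both prenyloxy groups, attacks the iminium carbon, loss of triflate and of the ring proton gives the cyclic 4-iminium salt, and buffered water exchanges NMe2 for O. The closest known reaction type is the intramolecular Vilsmeier–Haack (Friedel–Crafts-type) ketone synthesis from a Tf2O- or POCl3-activated N,N-dialkylamide and a phloroglucinol ether. Ring C closes in a 6-exo-trig mode at the iminium carbon (6-exo-dig if the keteniminium ion is the electrophile), with the arene C=C bond inside the new ring. No stereocenter is formed; C2, set in step 4, has no bond made or broken, and keeping the iminium salt cold, free of unhindered base and hydrolysing it at pH 5 should prevent reversible C2–O1 opening through the enamine. Site selectivity needs no control, because the two carbons ortho to the ether oxygen are equivalent by the local twofold symmetry of the 3,5-bis(prenyloxy)phenyl ring and the tether cannot reach the para carbon; the acid-labile prenyl ethers should survive because the hindered pyridine takes up the triflic acid. The closure breaks that symmetry: the prenyloxy group next to the new C4 becomes O5, peri to the carbonyl, and the other becomes O7, which is the difference step 6 uses.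

Step 6
Reactants: 13 (S)-5,7-bis(prenyloxy)-2-phenylchroman-4-one
Product: 16 (S)-5-hydroxy-8-prenyl-7-prenyloxy-2-phenylchroman-4-one (target), via ortho-dienone 14 (not isolated), via para-dienone 15 (not isolated)
Conditions: Eu(fod)3 (10 mol %), CHCl3, 60 °C, sealed tube
Reagents that add atoms: none
Why: trivalent europium chelated between C4=O and O5 should accelerate the aromatic Claisen [3,3] shift of the peri prenyl ether alone to C6 (C4a is blocked), and the ortho-dienone should pass the allyl unit on to C8 by a Cope [3,3] shift and then enolise to the chelated 5-phenol (domino Claisen–Cope rearrangement), leaving the unchelated 7-O-prenyl ether and C2 untouched.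

**Compound list**

1 | 5-bromoresorcinol (5-bromobenzene-1,3-diol) | Oc1cc(O)cc(Br)c1 | starting material
2 | prenyl bromide (1-bromo-3-methylbut-2-ene) | CC(C)=CCBr | starting material
3 | 1-bromo-3,5-bis[(3-methylbut-2-en-1-yl)oxy]benzene | CC(C)=CCOc1cc(Br)cc(OCC=C(C)C)c1 | intermediate
4 | {3,5-bis[(3-methylbut-2-en-1-yl)oxy]phenyl}lithium | [Li]c1cc(OCC=C(C)C)cc(OCC=C(C)C)c1 | intermediate
5 | lithium {3,5-bis[(3-methylbut-2-en-1-yl)oxy]phenyl}trimethoxyborate | [Li+].CO[B-](OC)(OC)c1cc(OCC=C(C)C)cc(OCC=C(C)C)c1 | intermediate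
6 | 3,5-bis[(3-methylbut-2-en-1-yl)oxy]phenol | CC(C)=CCOc1cc(O)cc(OCC=C(C)C)c1 | intermediate
7 | ethyl (R)-3-hydroxy-3-phenylpropanoate | CCOC(=O)C[C@@H](O)c1ccccc1 | starting material
8 | dimethylamine | CNC | starting material
9 | (R)-3-hydroxy-N,N-dimethyl-3-phenylpropanamide | CN(C)C(=O)C[C@@H](O)c1ccccc1 | intermediate
10 | (S)-3-{3,5-bis[(3-methylbut-2-en-1-yl)oxy]phenoxy}-N,N-dimethyl-3-phenylpropanamide | CN(C)C(=O)C[C@H](Oc1cc(OCC=C(C)C)cc(OCC=C(C)C)c1)c1ccccc1 | intermediate
11 | (S)-N-{3-[3,5-bis(prenyloxy)phenoxy]-3-phenyl-1-(triflyloxy)propylidene}-N-methylmethanaminium triflate | C[N+](C)=C(OS(=O)(=O)C(F)(F)F)C[C@H](Oc1cc(OCC=C(C)C)cc(OCC=C(C)C)c1)c1ccccc1.[O-]S(=O)(=O)C(F)(F)F | intermediate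
12 | (S)-N-[5,7-bis(prenyloxy)-2-phenylchroman-4-ylidene]-N-methylmethanaminium triflate | CC(C)=CCOc1cc(OCC=C(C)C)c2c(c1)O[C@H](c1ccccc1)CC2=[N+](C)C.[O-]S(=O)(=O)C(F)(F)F | intermediate
13 | (2S)-5,7-bis[(3-methylbut-2-en-1-yl)oxy]-2-phenyl-2,3-dihydro-4H-chromen-4-one | CC(C)=CCOc1cc(OCC=C(C)C)c2c(c1)O[C@H](c1ccccc1)CC2=O | intermediate
14 | (2S)-6-(2-methylbut-3-en-2-yl)-7-[(3-methylbut-2-en-1-yl)oxy]-2-phenyl-2,3-dihydro-4H-chromene-4,5(6H)-dione (ortho-dienone, C6 configuration undefined) | O=C1C[C@@H](c2ccccc2)OC2=C1C(=O)C(C(C)(C)C=C)C(OCC=C(C)C)=C2 | intermediate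
15 | (2S)-8-(3-methylbut-2-en-1-yl)-7-[(3-methylbut-2-en-1-yl)oxy]-2-phenyl-2,3-dihydro-4H-chromene-4,5(8H)-dione (para-dienone, C8 configuration undefined) | O=C1C[C@@H](c2ccccc2)OC2=C1C(=O)C=C(OCC=C(C)C)C2CC=C(C)C | intermediate
16 | (2S)-5-hydroxy-8-(3-methylbut-2-en-1-yl)-7-[(3-methylbut-2-en-1-yl)oxy]-2-phenyl-2,3-dihydro-4H-chromen-4-one | CC(C)=CCOc1cc(O)c2c(c1CC=C(C)C)O[C@H](c1ccccc1)CC2=O | target

**Count**

Total steps: 6. Longest linear sequence: 5 steps (steps 1, 2, 4, 5, 6).

**Steps most likely to fail**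

Step 5. Three processes threaten it:
- loss of configuration at C2 by reversible opening of ring C at the iminium/enamine stage;
- β-elimination of the phenoxide from the activated amide before closure;
- acid-triggered loss or migration of prenyl groups.

Fallback: the same bond is closed with reversed polarity, by halogen–lithium exchange (Parham-type cyclisation) onto an N-methoxy-N-methylamide. The ketone then arises from a chelated tetrahedral adduct, with no iminium stage and no acid. It sets out from 6 and 7 and comes back at 13. Ortho-selective bromination of 6 (NBS, cat. i-Pr2NH, CH2Cl2, −78 °C) should give 2-bromo-3,5-bis(prenyloxy)phenol F1. Ester 7 is converted (MeNHOMe·HCl, i-PrMgCl, THF, −20 °C) into (R)-3-hydroxy-N-methoxy-N-methyl-3-phenylpropanamide F2. Mitsunobu coupling of the two (PPh3, DIAD, THF) with inversion gives (S)-3-[2-bromo-3,5-bis(prenyloxy)phenoxy]-N-methoxy-N-methyl-3-phenylpropanamide F3. Treatment with t-BuLi (2 equiv, THF, −78 °C) and aqueous work-up closes ring C to 13.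

Step 4. The activated β-carbinol may eliminate to the cinnamamide, and partial ionisation at the benzylic carbon may erode the inversion.

Fallback: the ether bond is made on a partner with no carbonyl group β to the carbinol, and the carbonyl is introduced afterwards. It sets out from 6 and comes back at 10. Mitsunobu reaction of 6 with commercial (R)-3-chloro-1-phenylpropan-1-ol (ClCC[C@@H](O)c1ccccc1; PPh3, DIAD, THF) should give (S)-1-(3-chloro-1-phenylpropoxy)-3,5-bis(prenyloxy)benzene F4. Displacement with CsOAc (DMF, 80 °C) gives (S)-3-[3,5-bis(prenyloxy)phenoxy]-3-phenylpropyl acetate F5. Methanolysis (K2CO3, MeOH) gives (S)-3-[3,5-bis(prenyloxy)phenoxy]-3-phenylpropan-1-ol F6. Oxidation (cat. TEMPO, PhI(OAc)2, MeCN–H2O) gives (S)-3-[3,5-bis(prenyloxy)phenoxy]-3-phenylpropanoic acid F7. Coupling with dimethylamine 8 (EDC·HCl, HOBt, i-Pr2NEt, CH2Cl2) returns 10.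

Step 6. The ortho-dienone may enolise before the Cope shift, which would stop the relay at C6 with the reversed allyl group, and the Lewis acid may cleave the prenyl ethers.

Fallback: the C8 prenyl group is delivered by an ortho-Claisen shift from O7 instead of the relay from O5. It sets out from 13 and comes back at 16. Removal of both prenyl ethers (cat. Yb(OTf)3, MeNO2, rt) should give (S)-pinocembrin F8. Alkylation of the non-chelated 7-OH (3-chloro-3-methylbut-1-yne, K2CO3, KI, cat. CuI, acetone) gives (S)-5-hydroxy-7-[(2-methylbut-3-yn-2-yl)oxy]-2-phenylchroman-4-one F9. Semi-hydrogenation (H2, Pd/CaCO3 poisoned with Pb(OAc)2, quinoline, EtOAc) gives (S)-5-hydroxy-7-[(2-methylbut-3-en-2-yl)oxy]-2-phenylchroman-4-one F10. Aromatic Claisen [3,3] rearrangement (toluene, 110 °C) should place a normal prenyl group mainly at C8 and give (S)-8-prenylpinocembrin F11; the C6 isomer is removed. Prenyl bromide 2 with K2CO3 in acetone at rt then alkylates only the non-chelated 7-OH and gives 16.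

**Further compounds**

F1 | step 5 | 2-bromo-3,5-bis[(3-methylbut-2-en-1-yl)oxy]phenol | CC(C)=CCOc1cc(O)c(Br)c(OCC=C(C)C)c1
F2 | step 5 | (R)-3-hydroxy-N-methoxy-N-methyl-3-phenylpropanamide | CON(C)C(=O)C[C@@H](O)c1ccccc1
F3 | step 5 | (S)-3-{2-bromo-3,5-bis[(3-methylbut-2-en-1-yl)oxy]phenoxy}-N-methoxy-N-methyl-3-phenylpropanamide | CON(C)C(=O)C[C@H](Oc1cc(OCC=C(C)C)cc(OCC=C(C)C)c1Br)c1ccccc1
F4 | step 4 | (S)-1-(3-chloro-1-phenylpropoxy)-3,5-bis[(3-methylbut-2-en-1-yl)oxy]benzene | ClCC[C@H](Oc1cc(OCC=C(C)C)cc(OCC=C(C)C)c1)c1ccccc1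
F5 | step 4 | (S)-3-{3,5-bis[(3-methylbut-2-en-1-yl)oxy]phenoxy}-3-phenylpropyl acetate | CC(=O)OCC[C@H](Oc1cc(OCC=C(C)C)cc(OCC=C(C)C)c1)c1ccccc1
F6 | step 4 | (S)-3-{3,5-bis[(3-methylbut-2-en-1-yl)oxy]phenoxy}-3-phenylpropan-1-ol | OCC[C@H](Oc1cc(OCC=C(C)C)cc(OCC=C(C)C)c1)c1ccccc1
F7 | step 4 | (S)-3-{3,5-bis[(3-methylbut-2-en-1-yl)oxy]phenoxy}-3-phenylpropanoic acid | OC(=O)C[C@H](Oc1cc(OCC=C(C)C)cc(OCC=C(C)C)c1)c1ccccc1
F8 | step 6 | (S)-pinocembrin, (2S)-5,7-dihydroxy-2-phenyl-2,3-dihydro-4H-chromen-4-one | Oc1cc(O)c2c(c1)O[C@H](c1ccccc1)CC2=O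
F9 | step 6 | (2S)-5-hydroxy-7-[(2-methylbut-3-yn-2-yl)oxy]-2-phenyl-2,3-dihydro-4H-chromen-4-one | C#CC(C)(C)Oc1cc(O)c2c(c1)O[C@H](c1ccccc1)CC2=O
F10 | step 6 | (2S)-5-hydroxy-7-[(2-methylbut-3-en-2-yl)oxy]-2-phenyl-2,3-dihydro-4H-chromen-4-one | C=CC(C)(C)Oc1cc(O)c2c(c1)O[C@H](c1ccccc1)CC2=O
F11 | step 6 | (S)-8-prenylpinocembrin, (2S)-5,7-dihydroxy-8-(3-methylbut-2-en-1-yl)-2-phenyl-2,3-dihydro-4H-chromen-4-one | CC(C)=CCc1c(O)cc(O)c2c1O[C@H](c1ccccc1)CC2=O
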